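## Retrosynthetic overview

1. The target is an ent-labdane. C4, C5, C9, C10 and both carbocycles are bought in andrographolide (1); no carbocycle is built.
2. Key disconnection C12–C13 (sp3–sp2): a visible-light nickel/iridium deoxygenative coupling joins a C12 alcohol to an (E)-enol triflate that carries C13–C16. The triflate geometry becomes the 13Z alkene; tert-butyl ester cleavage follows.
3. The C12 alcohol comes from permanganate cleavage of C12=C13 of the andrographolide side chain (the butenolide ring is cut away), then NaBH4.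
4. The C3–OH is removed by radical fragmentation of a 3,19-cyclic thionocarbonate. This is the only ring formed in the route: made in step 1, opened in step 2. C19 is then acetylated.
5. The enol triflate comes from tert-butyl 4-acetoxy-3-oxobutanoate, made from tert-butyl 4-chloro-3-oxobutanoate.

Assumption: the SMILES is read as (13Z)-16,19-diacetoxy-ent-labda-8(17),13-dien-15-oic acid, whose C4, C5, C9 and C10 centres are those of natural andrographolide; one-flask sequences count as one step.

## Route

Step 1
Reactants: 1 andrographolide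
Product: 2 andrographolide 3,19-cyclic thionocarbonate (six-membered C3–O–C(=S)–O–C19 ring; 14-OH free; 3R,4R,5S,9R,10S,14S)
Conditions: 1,1'-thiocarbonyldiimidazole (1.05 equiv), DMAP (cat.), THF, 0 °C to rt
Reagents that add atoms: 1,1'-thiocarbonyldiimidazole S=C(n1ccnc1)n1ccnc1
Why: Cyclic thionocarbonate formation; after the first acyl transfer to the primary C19–OH, ring closure onto the neighbouring C3–OH is intramolecular and outruns acylation of the lone allylic C14–OH (the same 1,3-diol preference seen in acetal formation on 1); no stereocentre is touched.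

Step 2
Reactants: 2 andrographolide 3,19-cyclic thionocarbonate
Product: 4 3-deoxyandrographolide (14,19-dihydroxy-ent-labda-8(17),12E-dien-16,15-olide; 4R,5S,9R,10S,14S), via stannyl thiocarbonate 3 (not isolated)
Conditions: Bu3SnH (1.5 equiv), AIBN (cat.), toluene/1,4-dioxane, 95 °C; then KF, AcOH, MeOH, rt
Reagents that add atoms: none
Why: Barton-type radical deoxygenation of a cyclic thionocarbonate; the tin radical adds to sulfur and the ring fragments at the C3–O bond (secondary radical) and not at the neopentyl primary C19–O bond, the C3 radical takes hydrogen from the stannane, and the S-stannyl thiocarbonate 3 left on O19 loses COS on buffered fluoride work-up; C3 stops being a stereocentre and C4 is untouched.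

Step 3
Reactants: 4 3-deoxyandrographolide
Product: 5 14,19-di-O-acetyl-3-deoxyandrographolide (4R,5S,9R,10S,14S)
Conditions: Ac2O (excess), pyridine, rt
Reagents that add atoms: acetic anhydride CC(=O)OC(C)=O
Why: Pyridine-promoted O-acetylation of both hydroxyls; it installs the C19 acetate of the target and ensures that the C12 hydroxyl made in step 4 is the only free OH (the C14 acetate leaves with the lactone).

Step 4
Reactants: 5 14,19-di-O-acetyl-3-deoxyandrographolide
Product: 7 19-acetoxy-13,14,15,16-tetranor-ent-labd-8(17)-en-12-ol (primary alcohol on the C9 two-carbon chain; 4R,5S,9R,10S), via aldehyde 6 (not isolated)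
Conditions: KMnO4 (1.4 equiv), MgSO4, THF/H2O, −10 °C; filter; then NaBH4, THF/MeOH, 0 °C
Reagents that add atoms: potassium permanganate [K+].[O-][Mn](=O)(=O)=O
Why: Oxidative alkene cleavage; permanganate should attack the electron-poor, conjugated C12=C13 bond faster than the hindered 1,1-disubstituted C8=C17 bond, and the resulting aldehyde 6 is reduced in the same flask by NaBH4 (acetates survive); C9 is β to the aldehyde and cannot epimerise.

Step 5
Reactants: 8 tert-butyl 4-chloro-3-oxobutanoate
Product: 9 tert-butyl 4-acetoxy-3-oxobutanoate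
Conditions: KOAc (1.5 equiv), AcOH (0.2 equiv), DMF, 25 °C
Reagents that add atoms: potassium acetate CC(=O)[O-].[K+]
Why: SN2 displacement of the activated α-chloroketone chloride by acetate, buffered with AcOH so that the β-keto ester does not self-condense.

Step 6
Reactants: 9 tert-butyl 4-acetoxy-3-oxobutanoate
Product: 10 tert-butyl (2E)-4-acetoxy-3-{[(trifluoromethyl)sulfonyl]oxy}but-2-enoate (OTf trans to the ester, CH2OAc cis to it)
Conditions: Tf2O (1.3 equiv), aq. Me4NOH, hexanes, 5 °C, 10 min
Reagents that add atoms: trifluoromethanesulfonic anhydride O=S(=O)(OS(=O)(=O)C(F)(F)F)C(F)(F)F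
Why: Stereoselective enol triflate formation; with the non-chelating tetramethylammonium counter-ion the β-keto ester enolate reacts from its dipole-minimised form and gives the (E)-enol triflate, which is the geometry needed at C13=C14.

Step 7
Reactants: 7 19-acetoxy-13,14,15,16-tetranor-ent-labd-8(17)-en-12-ol; 10 tert-butyl (2E)-4-acetoxy-3-{[(trifluoromethyl)sulfonyl]oxy}but-2-enoate
Product: 12 tert-butyl (13Z)-16,19-diacetoxy-ent-labda-8(17),13-dien-15-oate (4R,5S,9R,10S), via NHC–alcohol adduct 11 (not isolated)
Conditions: 5,7-di-tert-butyl-3-phenylbenzoxazol-3-ium tetrafluoroborate (1.1 equiv), pyridine (1.1 equiv), MTBE, rt, 20 min; then 10 (1.5 equiv), NiBr2(dtbbpy) (10 mol%), [Ir(ppy)2(dtbbpy)]PF6 (2 mol%), 2,4,6-collidine (2 equiv), DMA/MTBE, 450 nm LEDs, 25 °C (ppy = 2-phenylpyridinate; dtbbpy = 4,4'-di-tert-butyl-2,2'-bipyridine)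
Reagents that add atoms: none
Why: Proposed new method: the primary alcohol condenses with the benzoxazolium salt to aminal 11; the excited iridium photocatalyst oxidises its aniline nitrogen, collidine removes the now acidic aminal C–H, and β-scission of the exocyclic C–O bond releases the C12 primary radical (a pent-4-enyl radical, for which only 4-exo or 5-endo closure is open, so it does not cyclise) plus the benzoxazolone; zerovalent nickel, made from NiBr2(dtbbpy) by the reduced photocatalyst, inserts into the C–OTf bond of the vinylogous mixed anhydride 10 with retention, the alkenyl divalent nickel species captures the radical, and reductive elimination from trivalent nickel forms C12–C13 with C12 trans to the ester, so the (E)-geometry of 10 becomes the 13Z alkene; the closest known reaction types are the nickel/photoredox deoxygenative arylation of NHC-activated alcohols with aryl halides and the stereoretentive nickel or palladium cross-coupling of β-keto-ester enol triflates, but a stereodefined enol triflate as the C(sp2) partner of a deoxygenative alcohol coupling is not established; collidine replaces the usual quinuclidine because a nucleophilic amine would add to 10.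

Step 8
Reactants: 12 tert-butyl (13Z)-16,19-diacetoxy-ent-labda-8(17),13-dien-15-oate
Product: 14 (13Z)-16,19-diacetoxy-ent-labda-8(17),13-dien-15-oic acid (CNP0181814.1; 4R,5S,9R,10S), via trimethylsilyl ester 13 (not isolated)
Conditions: TMSOTf (2 equiv), 2,6-lutidine (3 equiv), CH2Cl2, 0 °C; then H2O (pH 5 buffer)
Reagents that add atoms: none
Why: Silyl-triflate-mediated tert-butyl ester cleavage; O-silylation of the ester carbonyl and loss of the tert-butyl cation as isobutene under lutidine buffering gives silyl ester 13, which hydrolyses on work-up, so the exocyclic alkene never meets protic acid and the acetates and the 13Z geometry are untouched.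

## Compound list

1 | andrographolide, (3E,4S)-3-{2-[(1R,4aS,5R,6R,8aS)-6-hydroxy-5-(hydroxymethyl)-5,8a-dimethyl-2-methylidenedecahydronaphthalen-1-yl]ethylidene}-4-hydroxyoxolan-2-one | C=C1CC[C@@H]2[C@](C)(CO)[C@H](O)CC[C@@]2(C)[C@@H]1C/C=C1/C(=O)OC[C@H]1O | starting material
2 | andrographolide 3,19-cyclic thionocarbonate | C=C1CC[C@@H]2[C@]3(C)COC(=S)O[C@@H]3CC[C@@]2(C)[C@@H]1C/C=C1/C(=O)OC[C@H]1O | intermediate
3 | stannyl thiocarbonate, 19-O-{[(tributylstannyl)sulfanyl]carbonyl}-3-deoxyandrographolide | C=C1CC[C@@H]2[C@](C)(COC(=O)S[Sn](CCCC)(CCCC)CCCC)CCC[C@@]2(C)[C@@H]1C/C=C1/C(=O)OC[C@H]1O | intermediate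
4 | 3-deoxyandrographolide | C=C1CC[C@@H]2[C@](C)(CO)CCC[C@@]2(C)[C@@H]1C/C=C1/C(=O)OC[C@H]1O | intermediate
5 | 14,19-di-O-acetyl-3-deoxyandrographolide | C=C1CC[C@@H]2[C@](C)(COC(C)=O)CCC[C@@]2(C)[C@@H]1C/C=C1/C(=O)OC[C@H]1OC(C)=O | intermediate
6 | aldehyde, 19-acetoxy-13,14,15,16-tetranor-ent-labd-8(17)-en-12-al | C=C1CC[C@@H]2[C@](C)(COC(C)=O)CCC[C@@]2(C)[C@@H]1CC=O | intermediate
7 | 19-acetoxy-13,14,15,16-tetranor-ent-labd-8(17)-en-12-ol | C=C1CC[C@@H]2[C@](C)(COC(C)=O)CCC[C@@]2(C)[C@@H]1CCO | intermediate
8 | tert-butyl 4-chloro-3-oxobutanoate | CC(C)(C)OC(=O)CC(=O)CCl | starting material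
9 | tert-butyl 4-acetoxy-3-oxobutanoate | CC(C)(C)OC(=O)CC(=O)COC(C)=O | intermediate
10 | tert-butyl (2E)-4-acetoxy-3-{[(trifluoromethyl)sulfonyl]oxy}but-2-enoate | CC(=O)OC/C(OS(=O)(=O)C(F)(F)F)=C\C(=O)OC(C)(C)C | intermediate
11 | NHC–alcohol adduct, 2-alkoxy-5,7-di-tert-butyl-3-phenyl-2,3-dihydrobenzoxazole of 7 (either epimer at the aminal carbon) | C=C1CC[C@@H]2[C@](C)(COC(C)=O)CCC[C@@]2(C)[C@@H]1CCOC1Oc2c(C(C)(C)C)cc(C(C)(C)C)cc2N1c1ccccc1 | intermediate
12 | tert-butyl (13Z)-16,19-diacetoxy-ent-labda-8(17),13-dien-15-oate | C=C1CC[C@@H]2[C@](C)(COC(C)=O)CCC[C@@]2(C)[C@@H]1CC/C(=C/C(=O)OC(C)(C)C)COC(C)=O | intermediate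
13 | trimethylsilyl ester, trimethylsilyl (13Z)-16,19-diacetoxy-ent-labda-8(17),13-dien-15-oate | C=C1CC[C@@H]2[C@](C)(COC(C)=O)CCC[C@@]2(C)[C@@H]1CC/C(=C/C(=O)O[Si](C)(C)C)COC(C)=O | intermediate
14 | (13Z)-16,19-diacetoxy-ent-labda-8(17),13-dien-15-oic acid (CNP0181814.1) | C=C1CC[C@@H]2[C@](C)(COC(C)=O)CCC[C@@]2(C)[C@@H]1CC/C(=C/C(=O)O)COC(C)=O | target

## Step count and risk

Total steps: 8 (steps 1–4, 7 and 8 on the main line; steps 5 and 6 make the coupling partner).
Longest linear sequence: 6 steps (1 → 2 → 4 → 5 → 7 → 12 → 14).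

The three steps most likely to fail:

**Step 7 (the proposed new coupling).** Three things could go wrong. Zerovalent nickel could ionise the allylic acetate of 10 or 12. The alkenyl divalent nickel intermediate could lose its geometry through an ester-chelated form. Collidine could prove too weak a base for the radical-forming step. The fallback is a thermal organozinc cross-coupling of known type. It sets out from 7, which is converted with I2, PPh3 and imidazole (CH2Cl2, 0 °C) into the primary iodide 19-acetoxy-12-iodo-13,14,15,16-tetranor-ent-labd-8(17)-ene F5. Zinc insertion (Zn dust, LiCl, THF, 40 °C) gives the alkylzinc iodide F6. A Negishi coupling with 10 (Pd(PPh3)4, THF, rt), in which zerovalent palladium inserts into the C–OTf bond with retention, comes back to the route at 12.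

**Step 4 (chemoselective cleavage).** Permanganate may also attack the exocyclic C8=C17 alkene or over-oxidise the aldehyde. The fallback masks that alkene and sets out from 5. mCPBA (NaHCO3, CH2Cl2, 0 °C) epoxidises only the electron-rich exocyclic alkene and gives the 8,17-epoxide of 5 F3; the epoxide carbon C8 is a transient centre and either epimer serves. Ozonolysis of the one remaining alkene (O3, CH2Cl2/MeOH, −78 °C; then NaBH4) gives the epoxy alcohol 19-acetoxy-8,17-epoxy-13,14,15,16-tetranor-ent-labdan-12-ol F4. Deoxygenation of the epoxide with WCl6/n-BuLi (THF, −78 °C to rt) restores the methylene group and comes back to the route at 7.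

**Step 1 (selective thionocarbonate formation next to the free C14–OH, and with it the regioselective fragmentation of step 2).** If the allylic hydroxyl competes for the reagent, a stepwise protect-then-deoxygenate sequence is used, setting out from 1. Ac2O (2.1 equiv) in pyridine at −20 to 0 °C acetylates the two more reactive hydroxyls and gives 14,19-di-O-acetylandrographolide F1. The hindered C3–OH is then converted with phenyl chlorothionoformate and DMAP (MeCN, rt) into 14,19-di-O-acetyl-3-O-(phenoxythiocarbonyl)andrographolide F2. Barton–McCombie reduction (Bu3SnH, AIBN, toluene, 90 °C) comes back to the route at 5, replacing steps 1–3.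

## Further compounds

F1 | step 1 | 14,19-di-O-acetylandrographolide | C=C1CC[C@@H]2[C@](C)(COC(C)=O)[C@H](O)CC[C@@]2(C)[C@@H]1C/C=C1/C(=O)OC[C@H]1OC(C)=O
F2 | step 1 | 14,19-di-O-acetyl-3-O-(phenoxythiocarbonyl)andrographolide | C=C1CC[C@@H]2[C@](C)(COC(C)=O)[C@H](OC(=S)Oc3ccccc3)CC[C@@]2(C)[C@@H]1C/C=C1/C(=O)OC[C@H]1OC(C)=O
F3 | step 4 | 8,17-epoxide of 5 (14,19-di-O-acetyl-8,17-epoxy-3-deoxyandrographolide, either C8 epimer) | O1CC12CC[C@@H]3[C@](C)(COC(C)=O)CCC[C@@]3(C)[C@@H]2C/C=C2/C(=O)OC[C@H]2OC(C)=O
F4 | step 4 | 19-acetoxy-8,17-epoxy-13,14,15,16-tetranor-ent-labdan-12-ol | O1CC12CC[C@@H]3[C@](C)(COC(C)=O)CCC[C@@]3(C)[C@@H]2CCO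
F5 | step 7 | 19-acetoxy-12-iodo-13,14,15,16-tetranor-ent-labd-8(17)-ene | C=C1CC[C@@H]2[C@](C)(COC(C)=O)CCC[C@@]2(C)[C@@H]1CCI
F6 | step 7 | alkylzinc iodide of F5, [19-acetoxy-13,14,15,16-tetranor-ent-labd-8(17)-en-12-yl]zinc iodide | C=C1CC[C@@H]2[C@](C)(COC(C)=O)CCC[C@@]2(C)[C@@H]1CC[Zn]I
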